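(The readings were computed from invented constants; scatter was added.)

**Questions.** 3 numbers are asked of the flask, and one earlier run, the ochre run, bears on them.

| setting | ochre | flask |
|---|---|---|
| left-handed substrate | 0.050 M | 0.050 M |
| right-handed substrate | 0.050 M | 0.050 M |
| partner | 0.15 M | 0.150 M |
| protic impurity | 0.025 M | 0.0250 M |
| free catalyst | 0.60 mM | 1.2 mM |
| remark | run made earlier |  |
| time |  | 12 min |

- ochre (time / min: left-handed substrate / %, right-handed substrate / %, left-handed product / %): 0.417: 35.5, 47.7, 14.2; 0.833: 29.9, 46.5, 20.1; 1.33: 25.0, 47.3, 24.6; 1.50: 24.9, 46.5, 25.7; 2.00: 23.0, 47.0, 27.7; 2.50: 22.1, 46.1, 27.6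

(scatter of a reading: 0.5 percentage points)

- free catalyst is single-handed; left-handed substrate and right-handed substrate are mirror images of each other, charged as a racemate, each of them at the stated concentration
- an excess is the difference of the two amounts in percent of their sum
- an excess is below zero if the other one leads
- no earlier run changes the charge of free catalyst; that part of a forecast is a guess

* part of the left-handed substrate and right-handed substrate charged together that has reacted at 12 min
* excess of left-handed product over right-handed product in the product at 12 min
* excess of right-handed substrate over left-handed substrate among what is left of the two at 12 min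

**Time.** The ochre run stalls, so I read how far its left-handed substrate falls before stopping. In the first round I treat the last reading as the end, a fall in ln c(left-handed substrate) of 0.816. Set against the reading at 1.33 min, that implies a decay constant of 1.42 min⁻¹, which leaves 2.86% of the work undone at the last reading. Put back, the fall becomes 0.841. If the flask decays as quickly, 12 min is 17.0 decay times, and by hand a longer run adds little.

**Charge.** I carry a value read from the ochre run, 1.40 mM⁻¹, the catalyst dose: the whole fall of ln c(left-handed substrate) per unit of free catalyst charged. The flask holds twice the ochre catalyst, and no earlier run changes that charge, so proportion is my guess. In the flask it leaves left-handed substrate at 9.31%. The last four right-handed readings of the ochre run average 46.7%, giving a selectivity factor of 12.4, as read there. So right-handed substrate in the flask ends at 43.7%. My answers for the flask are 47.0% reacted, product excess 73.2% and substrate excess 64.9%.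

**Forecast.** The forecast, judging that “the catalyst is dying”, gives 48.8%, 67.6% and 64.5%. It takes selectivity as about 10, and I take 12.4.

**Result.** The flask gives 49.0% reacted, product excess 71.2% and substrate excess 68.3%, so the forecast stands. At 12.0 min free catalyst is down to 0.0127% of its charge, with 50% of the partner still there.

    partner + protic impurity → quenched reagent (k = 35.2 M⁻¹ s⁻¹)
    partner + free catalyst + right-handed substrate → free catalyst + right-handed product (k = 20.3 M⁻² s⁻¹)
    partner + free catalyst → spent catalyst (k = 0.160 M⁻¹ s⁻¹)
    partner + free catalyst + left-handed substrate → free catalyst + left-handed product (k = 243 M⁻² s⁻¹)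

**Dose again.** My dose 1.40 mM⁻¹ reckoned 9.31% of left-handed substrate, and the flask holds 8.08%, which reads back as 1.52 mM⁻¹. Applied to the neighbour flask charged with 0.0020 M of free catalyst, 1.52 mM⁻¹ gives 2.39%, and that neighbour holds 2.40%.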